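Amounts come first: the four flasks share c(starting complex) and c(leaving ligand) and differ in c(incoming ligand).

| setting | spring | winter | Monday's | Saturday's |
|---|---|---|---|---|
| starting complex | 20 mM | 20 mM | 20 mM | 20 mM |
| incoming ligand | 29 mM | 55 mM | 80.0 mM | 40.0 mM |
| leaving ligand | 40 mM | 40 mM | 40.0 mM | 40.0 mM |
| remark | run made earlier | run made earlier |  |  |
| time |  |  | 30 min | 30 min |

| run | time / min | complex with three exchanged / % | complex with one exchanged / % |
|---|---|---|---|
| spring | 2.50 | 7.9 | 0 |
| spring | 5.00 | 8.1 | 0 |
| spring | 8.00 | 8.0 | 0 |
| spring | 15.0 | 7.3 | 0.1 |
| spring | 30.0 | 7.3 | 0 |
| winter | 6.00 | 79.4 | 0.1 |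
| winter | 12.0 | 82.5 | 0 |
| winter | 20.0 | 82.9 | 0.5 |
| winter | 25.0 | 84.1 | 0 |
| winter | 30.0 | 82.8 | 0 |

(readings scatter by 0.5 percentage points)

1. which of these holds the largest part of the starting complex at the end of Monday's (complex with three exchanged / complex with one exchanged / complex with two exchanged / starting complex)
2. which of these holds the largest part of the starting complex at the end of Saturday's (complex with three exchanged / complex with one exchanged / complex with two exchanged / starting complex)
3. amount of complex with three exchanged at the end of Monday's, in percent of the starting complex charged



Both earlier runs have levelled off by 12.0 min, so I compare plateaus, not times. Monday's charge gives 1.33 of what I call the supply number S, the incoming ligand charged over the 3 equivalents that full exchange of the starting complex demands. Spring stands at 0.483, winter at 0.917 and Saturday's at 0.667.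

Below 1 the charge falls short of what full exchange demands. Monday's lies above 1, which makes the starting complex the limiting reagent. Complex with three exchanged reads 7.3 % at spring's S and 82.8 % at winter's, so it climbs steeply between them. Saturday's supplies 2.00 equivalents, and I expect complex with two exchanged to lead there. On Monday's I commit to complex with three exchanged, close to 100 %. Whether one number is enough stays open, since S leaves out c(leaving ligand), which both runs held at 40 mM.

The forecast names complex with three exchanged for Monday's at 97 % and complex with two exchanged for Saturday's, reasoning that “nearly everything should reach three-exchanged”. The flask gives complex with three exchanged on Monday's at 96.2 %, and complex with two exchanged on Saturday's at 52.6 %.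

    starting complex + incoming ligand → leaving ligand + complex with one exchanged (k = 21.0 M⁻¹ s⁻¹)
    complex with one exchanged + incoming ligand → leaving ligand + complex with two exchanged (k = 43.0 M⁻¹ s⁻¹)
    complex with two exchanged + incoming ligand → leaving ligand + complex with three exchanged (k = 3.40 M⁻¹ s⁻¹)
    incoming ligand ⇌ dormant form (K = 0.650, k = 0.0200 s⁻¹)
    leaving ligand + complex with one exchanged → side product (k = 1.30 M⁻¹ s⁻¹)

At S of 1.33, Monday's gives 96.2 %, yet S holds no rate constant. The main reason for that height is the difference between the rate constants of the exchange steps, for the same run with that difference taken away reaches 90.6 %. A flask like Monday's but with 80 mM of starting complex has S of 0.333, below spring's, and there complex with three exchanged holds 2.35 %.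

The data were computed for substances that don't exist.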